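**Assumption:** the configurations used below were derived from the SMILES strings (C2' is R in the target and in 9) and no structure needed correction. The sense of induction in step 5 is taken to follow the magnesium-chelated chair model for Grignard additions to N-tert-butanesulfinyl aldimines in non-coordinating solvents. Flavone atoms are numbered O1 to C8a, piperidine atoms are primed.

## Structural features

The target is a 5,7-dihydroxyflavone: benzo ring A is fused to the 4-pyranone ring C, which carries the phenyl ring B at C2. At C6, between the two hydroxyl groups, ring A bears a 1-methylpiperidin-2-yl ring joined through C2'. C2' is the only stereocentre (R) and has no stereogenic neighbour, so the task is one of absolute configuration only. C2' is benzylic to a phloroglucinol-type ring, bonded to N1' and flanked by two ortho oxygens. The C2'–N1' bond can therefore open reversibly to a quinone methide (retro-Mannich path) under heat, base or strong acid, which would racemise the centre, most easily while ring A is still an electron-rich free phenol. Further fragile points are the enone C2=C3–C4=O (reducible), the tertiary amine (oxidation, quaternisation) and the acid-induced Wessely–Moser rearrangement of 5-hydroxyflavones, which exchanges C6 and C8 substituents. The real difficulties are the regiochemistry of ring C (O1 must be the oxygen para to the carbon bearing C2', or the 8-substituted isomer forms) and the setting of the R centre on an aryl carbon with two ortho substituents. The key step exploits the fact that the piperidine is the aminomethine C2' plus the four-carbon chain C3'–C6' returning to N1', so an aldimine of a ring A aldehyde and a 1,4-bifunctional butane supply every ring atom.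

## Logic of the disconnections

17 to 16: the two O–benzyl bonds at O5 and O7 are cut. The phenols ortho to C2' are the main source of configurational lability, so they are unmasked last. The gain is that all earlier chemistry runs on a non-phenolic ring. The forward step must cleave aryl benzyl ethers without hydrogen (C2'–N1' and C2=C3 must survive) and without heat.

16 to 12 and 13: O1–C2, C3–C4 and C4–C4a are cut, so ring C arises in one carbonylative three-component annulation. Because 12 has a single free hydroxyl, para to the carbon bearing C2', only the 6-substituted flavone can form. The flavone is reduced to an ortho-iodophenol and a terminal alkyne. The forward step needs carbonyl insertion to outrun direct alkynylation, 6-endo rather than 5-exo closure, and a moderate temperature.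

12 to 11: the C–I bond is cut. The halogen is the handle for C4–C4a and enters by electrophilic substitution ortho to the free phenol; the two open positions are equivalent by the local symmetry of the ring. The forward step must stop after one substitution and must not attack the ipso carbon bearing C2'.

11 to 9: the N1'–CH3 bond is cut and the N–S bond and the para O-acetal are restored. Auxiliary and acetal are both acid-labile and fall in one operation, after which the freed nitrogen takes a one-carbon unit. This returns to the direct product of ring construction. The forward step needs acid mild enough to keep C2'–N1' closed and a methylation that prefers nitrogen to the activated ring.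

9 to 5 and 7 (key step): C2'–C3' and N1'–C6' are cut. This removes the ring and the stereocentre at once and leaves a planar aldimine and an achiral four-carbon reagent. The forward step needs facial selectivity from sulfur, reaction of the C–Mg end before the C–Cl end, and then N-alkylation.

7 to 6: the C–Mg bond is traced back to C–Br; metal insertion must occur at bromine only.

5 to 3 and 4: the C=N bond is cut. Condensation of a hindered aldehyde needs a water-scavenging Lewis acid and should give the E isomer.

3 to 2 to 1: the two O–benzyl bonds and then the O–acetal bond are cut. The para oxygen must be marked differently from the ortho oxygens. The forward demand is mono-alkylation of the para hydroxyl, which rests on its higher acidity and its freedom from hydrogen bonding to the formyl group.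

## Other disconnections considered

Alternative 1: The cut removes the two ring A oxygens at C5 and C7 (two aryl C–O bonds), so that the stereocentre is made first on a simple aryl group.
- **Forward step:** the 4-silyloxyphenyl piperidine A1 would be borylated at both C–H bonds ortho to C2' by [Ir(OMe)(cod)]2, a hemilabile nitrogen ligand and B2pin2, with N1' holding the iridium boryl species nearby. NaBO3 would then convert both C–B bonds to C–OH, giving the resorcinol A2.
- **In its favour:** A1 has no ortho substituent and no chelating ether, so its stereocentre could be set by the same sulfinyl imine annulation with less doubt about the sense of induction; on this point the alternative is the better plan. The three oxygens also emerge already differentiated (para silylated, ortho free), which is at least the equal of the early differentiation chosen here.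
- **Against it:** the directing atom is a tertiary ring nitrogen on a branched benzylic carbon. The second borylation must occur beside a new boryl group on a crowded ring, so the reaction may well stop after one borylation. The oxidation frees the electron-rich resorcinol next to C2' early, the situation in which quinone-methide opening and air oxidation threaten. Both phenols must then be protected again (with a risk of N-quaternisation) before ring C can be closed on the para oxygen.
- **Comparison:** the structures converge (A2 after protection and desilylation corresponds to 11). Mechanistically a well-understood auxiliary-controlled addition is kept but a demanding twofold directed C–H activation is added. The count would be about two operations longer.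

Alternative 2: The cut goes through N1'–C2' and C2'–C3' at once; C4'–C5' is left for a later ring-closing metathesis.
- **Forward step:** the salicylaldehyde A3, the secondary amine A4 and the allylboronate A5 would combine under a chiral 3,3'-diphenyl-BINOL catalyst to give the homoallylic amine A6. Metathesis of its ammonium salt with a ruthenium alkylidene such as (H2IMes)(PCy3)Cl2Ru=CHPh would give the tetrahydropyridine A7, which is then hydrogenated.
- **In its favour:** the stereocentre is set catalytically and without a stoichiometric auxiliary. The N-methyl group is present from the start, so no N-deprotection or N-methylation is needed; on both points the alternative is the better plan. No organomagnesium reagent is used.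
- **Against it:** the ortho hydroxyl of A3 itself binds the boronate and opens a racemic background path that competes with the diol-bound reagent. The doubly ortho-oxygenated iminium ion is a weak electrophile. A3 needs three differently treated oxygens. The free hydroxyl of A6 sits ortho whereas ring C needs the para oxygen, so that hydroxyl must be capped and the para benzyl ether removed. Hydrogenation must saturate the alkene without cleaving the benzylic C2'–N1' bond.
- **Comparison:** the route is about equal in length to the chosen one on paper, and it could end with a mild acidic acetal cleavage instead of a Lewis acid. Its weakness is the uncertain enantiocontrol, whereas in the chosen plan the epimer at C2' is a separable diastereomer.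

Alternative 3: The cut is N1'–C2', made by C–H amination on an intact flavone; N1'–C6' follows later.
- **Forward step:** the O5 sulfamate A8, oxidised by PhI(OAc)2 under a chiral dirhodium catalyst such as Rh2(nap)4 of the appropriate handedness, would insert nitrogen into a benzylic C–H bond of the side chain and give the six-membered cyclic sulfamidate A9.
- **In its favour:** the stereocentre is created after the chromone is complete, so no later step can erode it; on this point the alternative is the better plan. The O5/O7 differentiation uses the chelation of the 5-hydroxyl, which is more reliable than the mono-alkylation in step 1. The second ring bond N1'–C6' would close in the same 6-exo-tet manner as in the chosen plan, an equal point.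
- **Against it:** the 6-alkylated chromone must itself be made regioselectively against the C8 isomer. Sulfamoylation of the chelated 5-hydroxyl is hard. Enantioselective nitrene insertion with such catalysts is developed mainly for alkyl sulfamates of 3-arylpropanols, not for aryl sulfamates on a chromone. The tether must finally be excised: the S–O bond opens readily but the N–S bond needs hot acid, conditions that invite Wessely–Moser isomerisation and racemisation. N-methylation is still required afterwards.
- **Comparison:** structurally elegant and mechanistically distinct, but longer, and the risk moves to the last steps.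

Key step: step 5

## Route

Step 1
Reactants: 1 2,4,6-trihydroxybenzaldehyde
Product: 2 2,6-dihydroxy-4-(methoxymethoxy)benzaldehyde
Conditions: MOMCl (1.0 equiv), iPr2NEt (1.1 equiv), CH2Cl2/THF, −10 → 0 °C
Reagents that add atoms: chloromethyl methyl ether, COCCl
Why: Williamson-type O-alkylation of the most acidic phenol; the 4-OH is para to the formyl group and is not tied up in a hydrogen bond to the carbonyl oxygen, so one equivalent of a reactive alkyl chloride should alkylate it first, and any bis-acetal is removed by chromatography.

Step 2
Reactants: 2 2,6-dihydroxy-4-(methoxymethoxy)benzaldehyde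
Product: 3 2,6-bis(benzyloxy)-4-(methoxymethoxy)benzaldehyde
Conditions: BnBr (2.4 equiv), K2CO3 (3 equiv), DMF, 50 °C
Reagents that add atoms: benzyl bromide, BrCc1ccccc1
Why: Williamson ether synthesis on the two hydrogen-bonded ortho phenols, which need a carbonate base in a dipolar solvent and gentle heating; the aryl acetal and the aldehyde are stable to base.

Step 3
Reactants: 3 2,6-bis(benzyloxy)-4-(methoxymethoxy)benzaldehyde; 4 tert-butanesulfinamide (of the enantiomeric series that gives R at C2' in the chelated addition of step 5)
Product: 5 (E)-N-[2,6-bis(benzyloxy)-4-(methoxymethoxy)benzylidene]-2-methylpropane-2-sulfinamide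
Conditions: Ti(OEt)4 (2 equiv), THF, 65 °C
Reagents that add atoms: none
Why: Ti(OEt)4-mediated condensation of an aldehyde with a primary sulfinamide (N-sulfinyl imine formation); the Lewis acid activates the hindered carbonyl and takes up the water, only the E aldimine is expected, and the sulfur stereocentre is not touched.

Step 4
Reactants: 6 1-bromo-4-chlorobutane
Product: 7 4-chlorobutylmagnesium bromide (titrated Et2O solution, used directly)
Conditions: Mg turnings (1.2 equiv), cat. I2, Et2O, 0 → 25 °C
Reagents that add atoms: magnesium, [Mg]
Why: Grignard formation by insertion of Mg into the weaker C–Br bond; the primary C–Cl bond does not insert under these conditions and self-alkylation would have to form a cyclobutane, so the reagent should be stable in solution.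

Step 5
Reactants: 5 (E)-N-[2,6-bis(benzyloxy)-4-(methoxymethoxy)benzylidene]-2-methylpropane-2-sulfinamide; 7 4-chlorobutylmagnesium bromide
Product: 9 (2R)-2-[2,6-bis(benzyloxy)-4-(methoxymethoxy)phenyl]-1-(tert-butylsulfinyl)piperidine, via open-chain N-magnesio chloropentyl sulfinamide 8 (not isolated)
Conditions: 7 (2 equiv, Et2O solution), toluene, −78 → −40 °C; then KN(SiMe3)2 (2.5 equiv, toluene), THF, −40 → 25 °C
Reagents that add atoms: none
Why: 1,2-Addition of a Grignard reagent to an N-tert-butanesulfinyl aldimine followed by intramolecular N-alkylation of the metalated sulfinamide, the known addition/cyclisation sequence for 2-substituted azacycles. In toluene, with only the Et2O carried in with 7, magnesium binds the sulfinyl oxygen and delivers the butyl carbon to the imine carbon through a six-membered Zimmerman–Traxler-type chair in which the tert-butyl and aryl groups are equatorial; with the appropriate configuration at sulfur this exposes the face that gives R at C2', so the sulfur stereocentre is the sole controlling element. The primary C–Cl bond is inert at −78 to −40 °C, so 8 forms as the bromomagnesium sulfinamide (C2'–C3' made). KN(SiMe3)2 then exchanges magnesium for potassium, and the more nucleophilic nitrogen anion closes the piperidine by 6-exo-tet SN2 displacement of chloride (N1'–C6'); nitrogen rather than sulfinyl oxygen attacks because only that gives a six-membered ring. The step needs facial selectivity, secured by the auxiliary and the non-coordinating medium, and the C2' epimer, being a diastereomer, is removable on silica. It needs chemoselectivity within the reagent (the C–Mg end adds, the C–Cl end waits), secured by temperature. It needs tolerance of two ortho substituents, which the unhindered aldimine carbon provides. No benzylic cation is formed at any point, so the electron-rich ring and both kinds of ether are left alone.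

Step 6
Reactants: 9 (2R)-2-[2,6-bis(benzyloxy)-4-(methoxymethoxy)phenyl]-1-(tert-butylsulfinyl)piperidine
Product: 11 3,5-bis(benzyloxy)-4-[(2R)-1-methylpiperidin-2-yl]phenol, via aminophenol hydrochloride 10 (not isolated)
Conditions: HCl (4 M in dioxane), MeOH, 0 → 25 °C; evaporate; then 37% aq. CH2O (1.5 equiv), NaBH(OAc)3, NaOAc, THF, 0 °C
Reagents that add atoms: formaldehyde, C=O
Why: Acidic methanolysis cleaves the N–S bond of the sulfinamide and the aryl acetal in one operation while the nitrogen stays protonated, which disfavours ionisation of C2'–N1'; salt 10 is then N-methylated by reductive amination, the iminium ion being reduced by NaBH(OAc)3 faster than formaldehyde can attack the activated ring. The stereocentre takes no part in either event.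

Step 7
Reactants: 11 3,5-bis(benzyloxy)-4-[(2R)-1-methylpiperidin-2-yl]phenol
Product: 12 3,5-bis(benzyloxy)-2-iodo-4-[(2R)-1-methylpiperidin-2-yl]phenol
Conditions: NIS (1.0 equiv), CF3CO2H (2 equiv), MeCN, −30 → 0 °C
Reagents that add atoms: N-iodosuccinimide, O=C1CCC(=O)N1I
Why: Electrophilic aromatic iodination ortho to the free phenol, at either of two equivalent positions; the amine is protonated, which blocks N-iodination and ipso attack with loss of the side chain as an iminium ion, and one equivalent of reagent in the cold should stop at the monoiodide because iodine deactivates the ring.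

Step 8
Reactants: 12 3,5-bis(benzyloxy)-2-iodo-4-[(2R)-1-methylpiperidin-2-yl]phenol; 13 phenylacetylene
Product: 16 5,7-bis(benzyloxy)-6-[(2R)-1-methylpiperidin-2-yl]-2-phenyl-4H-chromen-4-one, via ortho-hydroxyaryl ynone 14 (not isolated), via diethylamino enone 15 (not isolated)
Conditions: PdCl2(dppf) (5 mol %), CO (3 atm), Et2NH, DMF, 60 °C
Reagents that add atoms: carbon monoxide, [C-]#[O+]
Why: Carbonylative Sonogashira coupling of an ortho-iodophenol with a terminal alkyne followed by amine-mediated annulation: oxidative addition of zerovalent palladium into C–I, CO insertion and alkynylation of the acyl palladium give 14, Et2NH adds to it to form 15, and the phenol displaces the amine by addition–elimination, which forces the six-membered pyranone and excludes the 5-exo aurone. The only free hydroxyl is para to the carbon bearing C2', so only the 6-substituted flavone can form, and the stereocentre is remote from all bond changes.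

Step 9
Reactants: 16 5,7-bis(benzyloxy)-6-[(2R)-1-methylpiperidin-2-yl]-2-phenyl-4H-chromen-4-one
Product: 17 5,7-dihydroxy-6-[(2R)-1-methylpiperidin-2-yl]-2-phenyl-4H-chromen-4-one (target)
Conditions: BCl3 (6 equiv), C6HMe5 (6 equiv), CH2Cl2, −78 → −40 °C; MeOH, then aq. NaHCO3
Reagents that add atoms: none
Why: Lewis-acid cleavage of aryl benzyl ethers with a non-basic arene as benzyl cation trap (Friedel–Crafts capture) works in the cold and is helped at O5 by chelation to the C4 carbonyl; unlike hydrogenolysis it leaves the benzylic C2'–N1' bond and C2=C3 untouched.

## Compound list

1 | 2,4,6-trihydroxybenzaldehyde | O=Cc1c(O)cc(O)cc1O | starting material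
2 | 2,6-dihydroxy-4-(methoxymethoxy)benzaldehyde | O=Cc1c(O)cc(OCOC)cc1O | intermediate
3 | 2,6-bis(benzyloxy)-4-(methoxymethoxy)benzaldehyde | O=Cc1c(OCc2ccccc2)cc(OCOC)cc1OCc1ccccc1 | intermediate
4 | tert-butanesulfinamide (one enantiomer; sulfur is drawn without its configuration throughout 4, 5, 8, 9 and F1 to F4) | CC(C)(C)S(=O)N | starting material
5 | (E)-N-[2,6-bis(benzyloxy)-4-(methoxymethoxy)benzylidene]-2-methylpropane-2-sulfinamide | CC(C)(C)S(=O)/N=C/c1c(OCc2ccccc2)cc(OCOC)cc1OCc1ccccc1 | intermediate
6 | 1-bromo-4-chlorobutane | ClCCCCBr | starting material
7 | 4-chlorobutylmagnesium bromide | ClCCCC[Mg]Br | intermediate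
8 | bromomagnesium salt of N-{(1R)-1-[2,6-bis(benzyloxy)-4-(methoxymethoxy)phenyl]-5-chloropentyl}-2-methylpropane-2-sulfinamide | CC(C)(C)S(=O)N([Mg]Br)[C@H](CCCCCl)c1c(OCc2ccccc2)cc(OCOC)cc1OCc1ccccc1 | intermediate (not isolated)
9 | (2R)-2-[2,6-bis(benzyloxy)-4-(methoxymethoxy)phenyl]-1-(tert-butylsulfinyl)piperidine | CC(C)(C)S(=O)N1CCCC[C@@H]1c1c(OCc2ccccc2)cc(OCOC)cc1OCc1ccccc1 | intermediate
10 | 3,5-bis(benzyloxy)-4-[(2R)-piperidin-2-yl]phenol hydrochloride | [Cl-].[NH2+]1CCCC[C@@H]1c1c(OCc2ccccc2)cc(O)cc1OCc1ccccc1 | intermediate (not isolated)
11 | 3,5-bis(benzyloxy)-4-[(2R)-1-methylpiperidin-2-yl]phenol | CN1CCCC[C@@H]1c1c(OCc2ccccc2)cc(O)cc1OCc1ccccc1 | intermediate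
12 | 3,5-bis(benzyloxy)-2-iodo-4-[(2R)-1-methylpiperidin-2-yl]phenol | CN1CCCC[C@@H]1c1c(OCc2ccccc2)cc(O)c(I)c1OCc1ccccc1 | intermediate
13 | phenylacetylene | C#Cc1ccccc1 | starting material
14 | 1-{2,4-bis(benzyloxy)-6-hydroxy-3-[(2R)-1-methylpiperidin-2-yl]phenyl}-3-phenylprop-2-yn-1-one | CN1CCCC[C@@H]1c1c(OCc2ccccc2)cc(O)c(C(=O)C#Cc2ccccc2)c1OCc1ccccc1 | intermediate (not isolated)
15 | 1-{2,4-bis(benzyloxy)-6-hydroxy-3-[(2R)-1-methylpiperidin-2-yl]phenyl}-3-(diethylamino)-3-phenylprop-2-en-1-one (alkene geometry not fixed) | CCN(CC)C(=CC(=O)c1c(O)cc(OCc2ccccc2)c([C@H]2CCCCN2C)c1OCc1ccccc1)c1ccccc1 | intermediate (not isolated)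
16 | 5,7-bis(benzyloxy)-6-[(2R)-1-methylpiperidin-2-yl]-2-phenyl-4H-chromen-4-one | CN1CCCC[C@@H]1c1c(OCc2ccccc2)cc2oc(-c3ccccc3)cc(=O)c2c1OCc1ccccc1 | intermediate
17 | 5,7-dihydroxy-6-[(2R)-1-methylpiperidin-2-yl]-2-phenyl-4H-chromen-4-one | CN1CCCC[C@@H]1c1c(O)cc2oc(-c3ccccc3)cc(=O)c2c1O | target

## Step count and least certain steps

Total step count: 9 (step 4 prepares reagent 7). Longest linear sequence: 8 steps (1 to 17 through steps 1, 2, 3, 5, 6, 7, 8 and 9).

**Step 5 (key step).** The most likely failure is erosion or inversion of facial selectivity: the ortho benzyloxy oxygens or the ethereal cosolvent may displace the sulfinyl oxygen from magnesium, so that part of the addition runs through an open transition state. A lesser risk is slow ring closure of the hindered sulfinamide anion, with elimination of HCl competing. The fallback adopts the open mode deliberately and changes the stereochemical model. It sets out from 3 and comes back at 11. Compound 3 would be condensed (Ti(OEt)4, THF) with the mirror-image auxiliary tert-butanesulfinamide F1 (the enantiomer that delivers R at C2' in this mode) to give (E)-N-[2,6-bis(benzyloxy)-4-(methoxymethoxy)benzylidene]-2-methylpropane-2-sulfinamide F2. Addition of 7 in THF alone, where the solvent saturates magnesium and the non-chelated transition state inverts the sense of attack relative to sulfur, should give the open-chain bromomagnesium sulfinamide F3 with R at C2'. KN(SiMe3)2 would then close it to (2R)-2-[2,6-bis(benzyloxy)-4-(methoxymethoxy)phenyl]-1-(tert-butylsulfinyl)piperidine F4. F4 loses its auxiliary and acetal under the conditions of step 6 and so rejoins the route at 11 through 10.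

**Step 8.** Carbonyl insertion and alkynylation at an aryl palladium flanked by two ortho substituents may be slow, which would let aminocarbonylation by Et2NH or direct alkynylation (leading to a benzofuran) compete. Prolonged heating with base may also cause partial racemisation through reversible quinone-methide opening of the para-hydroxybenzylamine. The fallback uses no palladium and no heat; it sets out from 12 and comes back at 16. Compound 12 would be deprotonated with MeMgCl and subjected to iodine–magnesium exchange with iPrMgCl·LiCl (THF, −20 °C) to give the dimagnesium species chloromagnesium 3,5-bis(benzyloxy)-2-(chloromagnesio)-4-[(2R)-1-methylpiperidin-2-yl]phenolate F5. F5 would be acylated by the Weinreb amide N-methoxy-N-methyl-3-phenylpropiolamide F6 to give 14, now isolated. Stirring 14 with Et2NH at room temperature should close it through 15 to 16.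

**Step 7.** Over-iodination at the second ortho position and ipso substitution at the carbon bearing C2' are the likely failures. The fallback replaces halogenation by formylation, which deactivates the ring after one substitution; it sets out from 11, bypasses 12 and comes back at 16. Vilsmeier–Haack formylation of 11 (POCl3, DMF, 0 → 25 °C; aq. NaOAc) should give 4,6-bis(benzyloxy)-2-hydroxy-5-[(2R)-1-methylpiperidin-2-yl]benzaldehyde F7. Addition of lithium phenylacetylide (PhC≡CLi) F8, made from 13 and n-BuLi (THF, −78 °C), would give 1-{2,4-bis(benzyloxy)-6-hydroxy-3-[(2R)-1-methylpiperidin-2-yl]phenyl}-3-phenylprop-2-yn-1-ol F9 as both carbinol epimers. MnO2 in CH2Cl2 would oxidise F9 to 14, which Et2NH closes through 15 to 16.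

**Step 6.** Formaldehyde may hydroxymethylate or aminomethylate the highly activated phenol ring (Mannich-type C-alkylation), and prolonged acid exposure may open the C2'–N1' bond by solvolysis. The fallback avoids formaldehyde; it sets out from 10 (isolated by evaporation) and comes back at 11. Compound 10 would be treated with ClCO2Me and NaHCO3 (CH2Cl2/H2O) to give methyl (2R)-2-{2,6-bis(benzyloxy)-4-[(methoxycarbonyl)oxy]phenyl}piperidine-1-carboxylate F10. LiAlH4 (THF, 0 → 50 °C) would reduce the carbamate to N-methyl and cleave the aryl carbonate, giving 11.

**Step 1.** Over-alkylation to the bis-acetal, or incomplete discrimination between the para and ortho hydroxyls, would lower the supply of 2. The fallback marks the para oxygen by C-formylation of a phenol that already carries the two benzyl ethers. It does not set out from a numbered compound: it replaces 1 and 2 and starts from purchased 3,5-bis(benzyloxy)phenol F11, coming back at 3. Vilsmeier–Haack formylation of F11 (POCl3, DMF, MeCN; aq. NaOAc) should occur mainly para to the hydroxyl and give 2,6-bis(benzyloxy)-4-hydroxybenzaldehyde F12, the ortho isomer being removed by chromatography. Alkylation of F12 with MOMCl and iPr2NEt gives 3.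

## Further compounds

F1 | step 5 | tert-butanesulfinamide (mirror image of 4) | CC(C)(C)S(=O)N
F2 | step 5 | (E)-N-[2,6-bis(benzyloxy)-4-(methoxymethoxy)benzylidene]-2-methylpropane-2-sulfinamide (mirror image of 5) | CC(C)(C)S(=O)/N=C/c1c(OCc2ccccc2)cc(OCOC)cc1OCc1ccccc1
F3 | step 5 | bromomagnesium salt of N-{(1R)-1-[2,6-bis(benzyloxy)-4-(methoxymethoxy)phenyl]-5-chloropentyl}-2-methylpropane-2-sulfinamide (sulfur epimer of 8) | CC(C)(C)S(=O)N([Mg]Br)[C@H](CCCCCl)c1c(OCc2ccccc2)cc(OCOC)cc1OCc1ccccc1
F4 | step 5 | (2R)-2-[2,6-bis(benzyloxy)-4-(methoxymethoxy)phenyl]-1-(tert-butylsulfinyl)piperidine (sulfur epimer of 9) | CC(C)(C)S(=O)N1CCCC[C@@H]1c1c(OCc2ccccc2)cc(OCOC)cc1OCc1ccccc1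
F5 | step 8 | chloromagnesium 3,5-bis(benzyloxy)-2-(chloromagnesio)-4-[(2R)-1-methylpiperidin-2-yl]phenolate | CN1CCCC[C@@H]1c1c(OCc2ccccc2)cc(O[Mg]Cl)c([Mg]Cl)c1OCc1ccccc1
F6 | step 8 | N-methoxy-N-methyl-3-phenylpropiolamide | CON(C)C(=O)C#Cc1ccccc1
F7 | step 7 | 4,6-bis(benzyloxy)-2-hydroxy-5-[(2R)-1-methylpiperidin-2-yl]benzaldehyde | CN1CCCC[C@@H]1c1c(OCc2ccccc2)cc(O)c(C=O)c1OCc1ccccc1
F8 | step 7 | lithium phenylacetylide | [Li]C#Cc1ccccc1
F9 | step 7 | 1-{2,4-bis(benzyloxy)-6-hydroxy-3-[(2R)-1-methylpiperidin-2-yl]phenyl}-3-phenylprop-2-yn-1-ol (both carbinol epimers) | CN1CCCC[C@@H]1c1c(OCc2ccccc2)cc(O)c(C(O)C#Cc2ccccc2)c1OCc1ccccc1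
F10 | step 6 | methyl (2R)-2-{2,6-bis(benzyloxy)-4-[(methoxycarbonyl)oxy]phenyl}piperidine-1-carboxylate | COC(=O)N1CCCC[C@@H]1c1c(OCc2ccccc2)cc(OC(=O)OC)cc1OCc1ccccc1
F11 | step 1 | 3,5-bis(benzyloxy)phenol | Oc1cc(OCc2ccccc2)cc(OCc2ccccc2)c1
F12 | step 1 | 2,6-bis(benzyloxy)-4-hydroxybenzaldehyde | O=Cc1c(OCc2ccccc2)cc(O)cc1OCc1ccccc1
A1 | alternative 1 | (2R)-1-methyl-2-[4-(triisopropylsilyloxy)phenyl]piperidine | CN1CCCC[C@@H]1c1ccc(O[Si](C(C)C)(C(C)C)C(C)C)cc1
A2 | alternative 1 | (2R)-2-[2,6-dihydroxy-4-(triisopropylsilyloxy)phenyl]-1-methylpiperidine | CN1CCCC[C@@H]1c1c(O)cc(O[Si](C(C)C)(C(C)C)C(C)C)cc1O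
A3 | alternative 2 | 4-(benzyloxy)-2-hydroxy-6-(methoxymethoxy)benzaldehyde | O=Cc1c(O)cc(OCc2ccccc2)cc1OCOC
A4 | alternative 2 | N-allylmethylamine | C=CCNC
A5 | alternative 2 | allylboronic acid pinacol ester | C=CCB1OC(C)(C)C(C)(C)O1
A6 | alternative 2 | 2-{(1R)-1-[allyl(methyl)amino]but-3-en-1-yl}-5-(benzyloxy)-3-(methoxymethoxy)phenol | C=CC[C@@H](N(C)CC=C)c1c(O)cc(OCc2ccccc2)cc1OCOC
A7 | alternative 2 | 5-(benzyloxy)-3-(methoxymethoxy)-2-[(2R)-1-methyl-1,2,3,6-tetrahydropyridin-2-yl]phenol | CN1CC=CC[C@@H]1c1c(O)cc(OCc2ccccc2)cc1OCOC
A8 | alternative 3 | 6-(5-chloropentyl)-7-(methoxymethoxy)-4-oxo-2-phenyl-4H-chromen-5-yl sulfamate | NS(=O)(=O)Oc1c(CCCCCCl)c(OCOC)cc2oc(-c3ccccc3)cc(=O)c12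
A9 | alternative 3 | (R)-configured six-membered cyclic sulfamidate fused across O5 and C6 of 7-O-(methoxymethyl)chrysin, with a 4-chlorobutyl group on the aminomethine carbon | ClCCCC[C@H]1NS(=O)(=O)Oc2c1c(OCOC)cc1oc(-c3ccccc3)cc(=O)c21
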